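**Retrosynthetic overview**

1. Ring C (the 4-pyranone) is the only ring that is built, and it is closed last: disconnect O1–C2 (acid cyclodehydration of an ortho-hydroxyaryl 1,3-diketone).
2. Disconnect the diketone at C2–C3 (flavone numbering): Claisen-type C-aroylation of a ring A methyl ketone polyanion with a purchased ring B aroyl chloride.
3. Disconnect the two ortho C–O bonds of the symmetric 2,4,6-trihydroxy-3,5-dimethoxyphenyl methyl ketone (future C5–OH and C8a–O1): a new twofold ketone-directed C–H hydroxylation of a purchased 4-hydroxy-3,5-dimethoxyphenyl methyl ketone.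
4. Ring A is symmetric about the acetyl axis, so ring closure can give only one flavone; no protecting group is isolated.
5. Ring order: A and B are bought as benzene rings; C is formed in the final step.

Assumption: the target has no stereocentre (it is achiral), so "single enantiomer" is taken to mean the single constitution given by the SMILES.

**Route**

Step 1
Reactants: 1 1-(4-hydroxy-3,5-dimethoxyphenyl)ethanone (acetosyringone)
Product: 5 1-(2,4,6-trihydroxy-3,5-dimethoxyphenyl)ethanone, via mono(trifluoroacetate) 2 (not isolated), via bis(trifluoroacetate) 3 (not isolated), via tris(trifluoroacetate) 4 (not isolated)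
Conditions: (CF3CO)2O/CF3CO2H (1:4), rt, 30 min; then Pd(OCOCF3)2 (10 mol %), K2S2O8 (5 equiv), 60 °C, 24 h; then H2O–THF, 40 °C
Reagents that add atoms: trifluoroacetic acid, OC(=O)C(F)(F)F (one carboxylate oxygen remains as each of the two new phenolic oxygens)
Why: Proposed new method: a one-flask twofold ketone-directed ortho C–H oxygenation that builds a hexasubstituted, penta-oxygenated ring; the free phenol is first masked as electron-poor ester 2, the acetyl oxygen then steers Pd(OCOCF3)2 to C–H palladation at C2 (concerted metalation–deprotonation; the only two ring C–H bonds are the ones ortho to the acetyl group and each is activated by one ortho and one para methoxy group, so there is no regiochemical alternative), K2S2O8 oxidises divalent to tetravalent palladium, C–O reductive elimination with trifluoroacetate gives 3, the acetyl group (still able to lie coplanar, carbonyl oxygen turned towards the remaining C6–H) repeats the cycle to give 4, and because every phenol stays a trifluoroacetate in the anhydride-containing medium neither catalyst chelation by an ortho-hydroxy ketone nor quinone formation can occur before the mild aqueous work-up releases 5; the closest known reaction type is the Pd(OAc)2- or Pd(OCOCF3)2-catalysed ketone-directed mono-ortho-hydroxylation of aryl ketones with K2S2O8 in CF3CO2H/(CF3CO)2O, which has not been shown as a double hydroxylation at two methoxy-flanked positions.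

Step 2
Reactants: 5 1-(2,4,6-trihydroxy-3,5-dimethoxyphenyl)ethanone; 6 3,4,5-trimethoxybenzoyl chloride
Product: 8 1-(2,4,6-trihydroxy-3,5-dimethoxyphenyl)-3-(3,4,5-trimethoxyphenyl)propane-1,3-dione, via tetralithium polyanion 7 (not isolated)
Conditions: LiN(SiMe3)2 (4.0 equiv), THF, −78 → −10 °C; then 6 (1.0 equiv), −78 °C → rt; then aq. HCl
Reagents that add atoms: none
Why: Claisen-type C-aroylation of a lithium polyanion: the ketone enolate carbon of 7 is its most nucleophilic site and takes the single equivalent of aroyl chloride, and any O-aroylation at an ortho phenoxide would funnel to the same diketone by Baker–Venkataraman acyl transfer, so the three phenols need no protection.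

Step 3
Reactants: 8 1-(2,4,6-trihydroxy-3,5-dimethoxyphenyl)-3-(3,4,5-trimethoxyphenyl)propane-1,3-dione
Product: 10 5,7-dihydroxy-6,8-dimethoxy-2-(3,4,5-trimethoxyphenyl)-4H-chromen-4-one, via 2-hydroxyflavanone hemiketal 9 (not isolated)
Conditions: AcOH, H2SO4 (cat.), 95 °C, 1 h
Reagents that add atoms: none
Why: Acid-catalysed cyclodehydration of an ortho-hydroxyaryl 1,3-diketone: one of the two equivalent ortho phenols adds to the ring B carbonyl to give hemiketal 9, which loses water to the aromatic 4-pyranone, the other ortho phenol becomes the hydrogen-bonded 5-OH, and no stereocentre is present in the product.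

**Compound list**

1 | 1-(4-hydroxy-3,5-dimethoxyphenyl)ethanone (acetosyringone) | CC(=O)c1cc(OC)c(O)c(OC)c1 | starting material
2 | 4-acetyl-2,6-dimethoxyphenyl trifluoroacetate (formed in the flask) | CC(=O)c1cc(OC)c(OC(=O)C(F)(F)F)c(OC)c1 | intermediate
3 | 4-acetyl-2,6-dimethoxybenzene-1,3-diyl bis(trifluoroacetate) (formed in the flask) | CC(=O)c1cc(OC)c(OC(=O)C(F)(F)F)c(OC)c1OC(=O)C(F)(F)F | intermediate
4 | 2-acetyl-4,6-dimethoxybenzene-1,3,5-triyl tris(trifluoroacetate) (formed in the flask) | CC(=O)c1c(OC(=O)C(F)(F)F)c(OC)c(OC(=O)C(F)(F)F)c(OC)c1OC(=O)C(F)(F)F | intermediate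
5 | 1-(2,4,6-trihydroxy-3,5-dimethoxyphenyl)ethanone | CC(=O)c1c(O)c(OC)c(O)c(OC)c1O | intermediate
6 | 3,4,5-trimethoxybenzoyl chloride | COc1cc(cc(OC)c1OC)C(Cl)=O | starting material
7 | tetralithium 2-(1-oxidoethenyl)-4,6-dimethoxybenzene-1,3,5-triolate (formed in the flask) | [Li+].[Li+].[Li+].[Li+].C=C([O-])c1c([O-])c(OC)c([O-])c(OC)c1[O-] | intermediate
8 | 1-(2,4,6-trihydroxy-3,5-dimethoxyphenyl)-3-(3,4,5-trimethoxyphenyl)propane-1,3-dione | COc1cc(cc(OC)c1OC)C(=O)CC(=O)c1c(O)c(OC)c(O)c(OC)c1O | intermediate
9 | 2,5,7-trihydroxy-6,8-dimethoxy-2-(3,4,5-trimethoxyphenyl)chroman-4-one (racemic hemiketal, formed in the flask) | COc1cc(cc(OC)c1OC)C1(O)CC(=O)c2c(O)c(OC)c(O)c(OC)c2O1 | intermediate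
10 | 5,7-dihydroxy-6,8-dimethoxy-2-(3,4,5-trimethoxyphenyl)-4H-chromen-4-one (5,7-dihydroxy-6,8,3',4',5'-pentamethoxyflavone) | COc1cc(-c2cc(=O)c3c(O)c(OC)c(O)c(OC)c3o2)cc(OC)c1OC | target

**Totals**

Total step count: 3. Longest linear sequence: 3 steps (1 → 5 → 8 → 10); 6 enters in step 2.

**Steps most likely to fail, with fallbacks**

Step 1 (proposed new double C–H hydroxylation; most likely to fail). Risks are stalling after the first hydroxylation and oxidative damage to the electron-rich ring. The fallback uses only known chemistry: electrophilic aromatic iodination followed by Ullmann-type hydroxylation of aryl iodides. It sets out from 1: NIS (2.3 equiv) with catalytic CF3CO2H in MeCN (rt → 50 °C) iodinates the only two free ring positions to give 1-(4-hydroxy-2,6-diiodo-3,5-dimethoxyphenyl)ethanone F1. CuI-catalysed hydroxylation of F1 (CuI, 1,10-phenanthroline, KOH, DMSO–H2O, 100 °C, argon; acidic work-up) replaces both iodides by hydroxyl. The fallback comes back to the route at 5.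

Step 2 (polyanion C-aroylation). Risks are poor solubility of the polyanion and proton transfer from the product diketone to unreacted enolate. The fallback replaces the intermolecular enolate acylation by an intramolecular O→C acyl transfer. It sets out from 5 and 6: exhaustive O-aroylation (6, 3.5 equiv, pyridine, DMAP cat., 0 °C → rt) gives 2-acetyl-4,6-dimethoxybenzene-1,3,5-triyl tris(3,4,5-trimethoxybenzoate) F2. Baker–Venkataraman rearrangement (KOH, pyridine, 50 °C) gives 1-[2-hydroxy-3,5-dimethoxy-4,6-bis(3,4,5-trimethoxybenzoyloxy)phenyl]-3-(3,4,5-trimethoxyphenyl)propane-1,3-dione F3. LiOH in THF–H2O (0 °C → rt, then acidification) removes the two remaining aryl esters. The fallback comes back to the route at 8.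

Step 3 (acid cyclodehydration). The risk is degradation of the free, penta-oxygenated triphenol 8 in hot acid. The fallback closes ring C under basic conditions and never passes through free 8 or an acid step. It sets out from 5 and 6: heating with 6 (4 equiv) and K2CO3 in acetone at reflux runs O-aroylation, acyl transfer, a second C-aroylation and ring closure in one flask. The product is 5-hydroxy-6,8-dimethoxy-4-oxo-3-(3,4,5-trimethoxybenzoyl)-2-(3,4,5-trimethoxyphenyl)-4H-chromen-7-yl 3,4,5-trimethoxybenzoate F4. Hot 5 % K2CO3 in EtOH–H2O (then acidification) cleaves the 7-O-ester and, by retro-Claisen reaction, the 3-aroyl group. The fallback comes back to the route at 10.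

**Further compounds**

F1 | step 1 | 1-(4-hydroxy-2,6-diiodo-3,5-dimethoxyphenyl)ethanone | CC(=O)c1c(I)c(OC)c(O)c(OC)c1I
F2 | step 2 | 2-acetyl-4,6-dimethoxybenzene-1,3,5-triyl tris(3,4,5-trimethoxybenzoate) | CC(=O)c1c(OC(=O)c2cc(OC)c(OC)c(OC)c2)c(OC)c(OC(=O)c2cc(OC)c(OC)c(OC)c2)c(OC)c1OC(=O)c1cc(OC)c(OC)c(OC)c1
F3 | step 2 | 1-[2-hydroxy-3,5-dimethoxy-4,6-bis(3,4,5-trimethoxybenzoyloxy)phenyl]-3-(3,4,5-trimethoxyphenyl)propane-1,3-dione | COc1cc(cc(OC)c1OC)C(=O)CC(=O)c1c(O)c(OC)c(OC(=O)c2cc(OC)c(OC)c(OC)c2)c(OC)c1OC(=O)c1cc(OC)c(OC)c(OC)c1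
F4 | step 3 | 5-hydroxy-6,8-dimethoxy-4-oxo-3-(3,4,5-trimethoxybenzoyl)-2-(3,4,5-trimethoxyphenyl)-4H-chromen-7-yl 3,4,5-trimethoxybenzoate | COc1cc(cc(OC)c1OC)C(=O)Oc1c(OC)c(O)c2c(c1OC)oc(-c1cc(OC)c(OC)c(OC)c1)c(C(=O)c1cc(OC)c(OC)c(OC)c1)c2=O
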